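**Retrosynthetic overview**
- The target is the penta-O-benzyl ether with the benzyl groups removed; that ether comes from a bis-(2S)-flav-3-ene by double hydroboration–oxidation, which sets C3 and C4 of the upper unit and C3 of the lower unit anti to each C2 aryl group.
- The bis-flav-3-ene comes from an acyclic bis(allylic alcohol) diphenol. Both pyran rings (ring C of each flavan unit) close in one chiral Brønsted acid catalysed double dehydrative cyclisation, which sets both C2 centres.
- The acyclic precursor comes from an aryllithium (made from a bromo allylic alcohol) adding 1,2 to a 2'-hydroxychalcone, so the C4–C6' interflavan bond exists before any heterocycle.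
- Both halves come from Claisen–Schmidt condensations of one acetophenone with two benzaldehydes; the bromo aldehyde comes from bromination of 3,4-bis(benzyloxy)benzaldehyde.
- Ring order: no heterocycle until step 6, then upper and lower pyran rings together.

Assumption: the (S)-configured catalyst in step 6 is taken to give the (2S)-chromene at both sites; the sense is checked on the first run and the mirror-image catalyst is used if it is opposite.

**Route**

Step 1
Reactants: 1 3,4-bis(benzyloxy)benzaldehyde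
Product: 2 4,5-bis(benzyloxy)-2-bromobenzaldehyde
Conditions: Br2 (1.1 equiv), NaOAc, AcOH, rt
Reagents that add atoms: bromine, BrBr
Why: Electrophilic aromatic bromination goes para to the 3-benzyloxy group and ortho to the formyl group (the site taken in veratraldehyde), with NaOAc buffering HBr so the benzyl ethers survive; no stereocentre is formed.

Step 2
Reactants: 2 4,5-bis(benzyloxy)-2-bromobenzaldehyde, 3 1-[4-(benzyloxy)-2-hydroxyphenyl]ethan-1-one
Product: 4 (E)-1-[4-(benzyloxy)-2-hydroxyphenyl]-3-[4,5-bis(benzyloxy)-2-bromophenyl]prop-2-en-1-one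
Conditions: KOH (50% aq), EtOH/THF, rt, 48 h; then 1 M HCl to pH 6 at 0 °C
Reagents that add atoms: none
Why: Claisen–Schmidt aldol condensation with E1cB dehydration gives the E-enone, and the aryl bromide and benzyl ethers are inert to hydroxide.

Step 3
Reactants: 4 (E)-1-[4-(benzyloxy)-2-hydroxyphenyl]-3-[4,5-bis(benzyloxy)-2-bromophenyl]prop-2-en-1-one
Product: 5 (E)-1-[4-(benzyloxy)-2-hydroxyphenyl]-3-[4,5-bis(benzyloxy)-2-bromophenyl]prop-2-en-1-ol (racemic)
Conditions: NaBH4 (3 equiv), THF/i-PrOH, 0 °C to rt; aq NaHCO3 work-up (pH 8), dried by toluene azeotrope below 30 °C, used crude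
Reagents that add atoms: none
Why: Borohydride 1,2-reduction of the 2'-hydroxychalcone carbonyl gives the allylic alcohol, which stays open-chain as long as it never meets acid; its carbinol centre is racemic on purpose because step 6 destroys it.

Step 4
Reactants: 3 1-[4-(benzyloxy)-2-hydroxyphenyl]ethan-1-one, 6 4-(benzyloxy)benzaldehyde
Product: 7 (E)-1-[4-(benzyloxy)-2-hydroxyphenyl]-3-[4-(benzyloxy)phenyl]prop-2-en-1-one
Conditions: KOH (50% aq), EtOH, rt, 24 h; then 1 M HCl to pH 6 at 0 °C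
Reagents that add atoms: none
Why: Claisen–Schmidt aldol condensation gives the E-chalcone, which crystallises from the reaction mixture.

Step 5
Reactants: 5 (E)-1-[4-(benzyloxy)-2-hydroxyphenyl]-3-[4,5-bis(benzyloxy)-2-bromophenyl]prop-2-en-1-ol, 7 (E)-1-[4-(benzyloxy)-2-hydroxyphenyl]-3-[4-(benzyloxy)phenyl]prop-2-en-1-one
Product: 11 (E)-1-[4-(benzyloxy)-2-hydroxyphenyl]-3-{4,5-bis(benzyloxy)-2-[(E)-1-[4-(benzyloxy)-2-hydroxyphenyl]-3-[4-(benzyloxy)phenyl]-1-hydroxyprop-2-en-1-yl]phenyl}prop-2-en-1-ol (diastereomer mixture at the two carbinol carbons), via trilithio aryllithium 8 (not isolated), via lithium chalcone phenoxide 9 (not isolated), via tetralithium adduct 10 (not isolated)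
Conditions: 5, n-BuLi (3.05 equiv), THF, −78 °C; 7 (1.2 equiv), LiN(SiMe3)2 (1.2 equiv), THF, −78 °C, added by cannula; −78 to −40 °C; pH 7 phosphate buffer; filtered through Et3N-deactivated silica
Reagents that add atoms: none
Why: Two O–H deprotonations followed by fast bromine–lithium exchange give a hard aryllithium that adds 1,2 to the lithium-chelated chalcone carbonyl (which has no enolisable hydrogen); the new tertiary carbinol is racemic, which does not matter because step 6 planarises it.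

Step 6
Reactants: 11 (E)-1-[4-(benzyloxy)-2-hydroxyphenyl]-3-{4,5-bis(benzyloxy)-2-[(E)-1-[4-(benzyloxy)-2-hydroxyphenyl]-3-[4-(benzyloxy)phenyl]-1-hydroxyprop-2-en-1-yl]phenyl}prop-2-en-1-ol
Product: 13 (2S)-7-(benzyloxy)-2-[4-(benzyloxy)phenyl]-4-{4,5-bis(benzyloxy)-2-[(2S)-7-(benzyloxy)-2H-chromen-2-yl]phenyl}-2H-chromene, via mono-chromene allylic alcohol 12 (not isolated)
Conditions: (S)-3,3'-bis(2,4,6-triisopropylphenyl)-H8-BINOL N-triflylphosphoramide (10 mol %), 4 Å MS, toluene, −78 °C, 48 h; Et3N quench at −78 °C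
Reagents that add atoms: none
Why: Proposed new method: the chiral N-triflylphosphoramide ionises each benzylic allylic alcohol (the tertiary one first) to an allyl cation / ortho-quinone methide held as a contact ion pair with the chiral phosphoramide anion, and the ortho phenol closes on the aryl-bearing allyl terminus (intramolecular allylic substitution, equivalently oxa-6π ring closure) inside that ion pair, so the anion and not the racemic carbinol centres chooses the face at each new C2 and both pyran rings form in the same operation; the closest known reaction is the chiral N-triflylphosphoramide-catalysed enantioselective cyclisation of 2-(1-hydroxy-1,3-diarylallyl)phenols to 2,4-diaryl-2H-chromenes, extended here to two sites at once and to a secondary carbinol.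

Step 7
Reactants: 13 (2S)-7-(benzyloxy)-2-[4-(benzyloxy)phenyl]-4-{4,5-bis(benzyloxy)-2-[(2S)-7-(benzyloxy)-2H-chromen-2-yl]phenyl}-2H-chromene
Product: 15 (2R,3S,4R)-7-(benzyloxy)-2-[4-(benzyloxy)phenyl]-4-{4,5-bis(benzyloxy)-2-[(2R,3S)-7-(benzyloxy)-3-hydroxy-3,4-dihydro-2H-chromen-2-yl]phenyl}-3,4-dihydro-2H-chromen-3-ol, via bis-alkylborane 14 (not isolated)
Conditions: BH3·THF (6 equiv), THF, 0 °C to rt, 12 h; then 3 M NaOH, 30% H2O2, 0 °C to rt
Reagents that add atoms: hydrogen peroxide, OO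
Why: Hydroboration–oxidation adds H and B syn across each C3=C4 bond on the face opposite the C2 aryl group, with boron at C3 (hydrogen goes to the benzylic C4 activated by the 7-alkoxy ring), and oxidation with retention gives 2,3-trans in both units and 3,4-trans (4-aryl cis to 2-aryl) in the upper unit.

Step 8
Reactants: 15 (2R,3S,4R)-7-(benzyloxy)-2-[4-(benzyloxy)phenyl]-4-{4,5-bis(benzyloxy)-2-[(2R,3S)-7-(benzyloxy)-3-hydroxy-3,4-dihydro-2H-chromen-2-yl]phenyl}-3,4-dihydro-2H-chromen-3-ol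
Product: 16 (2R,3S,4R)-4-{2-[(2R,3S)-3,7-dihydroxy-3,4-dihydro-2H-chromen-2-yl]-4,5-dihydroxyphenyl}-2-(4-hydroxyphenyl)-3,4-dihydro-2H-chromene-3,7-diol (target)
Conditions: H2 (1 atm), Pd(OH)2/C, THF/MeOH (1:1), rt
Reagents that add atoms: none
Why: Hydrogenolysis cleaves the five aryl benzyl ethers under neutral conditions that leave the chroman C2–O bonds, the diarylmethine C4 and all five stereocentres untouched, as is standard for benzylated flavan-3-ols.

**Compound list**

1 | 3,4-bis(benzyloxy)benzaldehyde | O=Cc1ccc(OCc2ccccc2)c(OCc2ccccc2)c1 | starting material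
2 | 4,5-bis(benzyloxy)-2-bromobenzaldehyde | O=Cc1cc(OCc2ccccc2)c(OCc2ccccc2)cc1Br | intermediate
3 | 1-[4-(benzyloxy)-2-hydroxyphenyl]ethan-1-one | CC(=O)c1ccc(OCc2ccccc2)cc1O | starting material
4 | (E)-1-[4-(benzyloxy)-2-hydroxyphenyl]-3-[4,5-bis(benzyloxy)-2-bromophenyl]prop-2-en-1-one | O=C(/C=C/c1cc(OCc2ccccc2)c(OCc2ccccc2)cc1Br)c1ccc(OCc2ccccc2)cc1O | intermediate
5 | (E)-1-[4-(benzyloxy)-2-hydroxyphenyl]-3-[4,5-bis(benzyloxy)-2-bromophenyl]prop-2-en-1-ol, racemic | OC(/C=C/c1cc(OCc2ccccc2)c(OCc2ccccc2)cc1Br)c1ccc(OCc2ccccc2)cc1O | intermediate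
6 | 4-(benzyloxy)benzaldehyde | O=Cc1ccc(OCc2ccccc2)cc1 | starting material
7 | (E)-1-[4-(benzyloxy)-2-hydroxyphenyl]-3-[4-(benzyloxy)phenyl]prop-2-en-1-one | O=C(/C=C/c1ccc(OCc2ccccc2)cc1)c1ccc(OCc2ccccc2)cc1O | intermediate
8 | O,O,C-trilithio derivative of 5 (lithium alkoxide, lithium phenoxide, aryllithium in place of bromine) | [Li]OC(/C=C/c1cc(OCc2ccccc2)c(OCc2ccccc2)cc1[Li])c1ccc(OCc2ccccc2)cc1O[Li] | intermediate
9 | lithium phenoxide of chalcone 7 | [Li]Oc1cc(OCc2ccccc2)ccc1C(=O)/C=C/c1ccc(OCc2ccccc2)cc1 | intermediate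
10 | tetralithium salt of 11 (two alkoxides, two phenoxides) | [Li]OC(/C=C/c1cc(OCc2ccccc2)c(OCc2ccccc2)cc1C(O[Li])(/C=C/c1ccc(OCc2ccccc2)cc1)c1ccc(OCc2ccccc2)cc1O[Li])c1ccc(OCc2ccccc2)cc1O[Li] | intermediate
11 | (E)-1-[4-(benzyloxy)-2-hydroxyphenyl]-3-{4,5-bis(benzyloxy)-2-[(E)-1-[4-(benzyloxy)-2-hydroxyphenyl]-3-[4-(benzyloxy)phenyl]-1-hydroxyprop-2-en-1-yl]phenyl}prop-2-en-1-ol, both carbinol centres unassigned | OC(/C=C/c1cc(OCc2ccccc2)c(OCc2ccccc2)cc1C(O)(/C=C/c1ccc(OCc2ccccc2)cc1)c1ccc(OCc2ccccc2)cc1O)c1ccc(OCc2ccccc2)cc1O | intermediate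
12 | (E)-1-[4-(benzyloxy)-2-hydroxyphenyl]-3-{4,5-bis(benzyloxy)-2-[(2S)-7-(benzyloxy)-2-[4-(benzyloxy)phenyl]-2H-chromen-4-yl]phenyl}prop-2-en-1-ol, carbinol centre unassigned | c1ccccc1COc1ccc([C@H]2Oc3cc(OCc4ccccc4)ccc3C(c3cc(OCc4ccccc4)c(OCc4ccccc4)cc3/C=C/C(O)c3ccc(OCc4ccccc4)cc3O)=C2)cc1 | intermediate
13 | (2S)-7-(benzyloxy)-2-[4-(benzyloxy)phenyl]-4-{4,5-bis(benzyloxy)-2-[(2S)-7-(benzyloxy)-2H-chromen-2-yl]phenyl}-2H-chromene | c1ccccc1COc1ccc([C@H]2Oc3cc(OCc4ccccc4)ccc3C(c3cc(OCc4ccccc4)c(OCc4ccccc4)cc3[C@H]3Oc4cc(OCc5ccccc5)ccc4C=C3)=C2)cc1 | intermediate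
14 | bis-alkylborane of 13, BH2 at C3 of each unit on the face opposite the C2 aryl group (same spatial arrangement as 15) | c1ccccc1COc1ccc([C@H]2Oc3cc(OCc4ccccc4)ccc3[C@@H](c3cc(OCc4ccccc4)c(OCc4ccccc4)cc3[C@H]3Oc4cc(OCc5ccccc5)ccc4C[C@@H]3B)[C@@H]2B)cc1 | intermediate
15 | (2R,3S,4R)-7-(benzyloxy)-2-[4-(benzyloxy)phenyl]-4-{4,5-bis(benzyloxy)-2-[(2R,3S)-7-(benzyloxy)-3-hydroxy-3,4-dihydro-2H-chromen-2-yl]phenyl}-3,4-dihydro-2H-chromen-3-ol | c1ccccc1COc1ccc([C@H]2Oc3cc(OCc4ccccc4)ccc3[C@@H](c3cc(OCc4ccccc4)c(OCc4ccccc4)cc3[C@H]3Oc4cc(OCc5ccccc5)ccc4C[C@@H]3O)[C@@H]2O)cc1 | intermediate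
16 | (2R,3S,4R)-4-{2-[(2R,3S)-3,7-dihydroxy-3,4-dihydro-2H-chromen-2-yl]-4,5-dihydroxyphenyl}-2-(4-hydroxyphenyl)-3,4-dihydro-2H-chromene-3,7-diol | Oc1ccc([C@H]2Oc3cc(O)ccc3[C@@H](c3cc(O)c(O)cc3[C@H]3Oc4cc(O)ccc4C[C@@H]3O)[C@@H]2O)cc1 | target

**Totals**

Total step count: 8. Longest linear sequence: 7 (steps 1, 2, 3, 5, 6, 7, 8); step 4 is a one-step side branch.

**Three steps most likely to fail**

Step 6 (double asymmetric cyclisation). The upper ring closure has close precedent. The lower one is a secondary carbinol next to a bulky, already chiral ortho substituent, so it may give low or mismatched selectivity, and the product could racemise by acid-promoted ring opening if it warms before the quench. Minor diastereomers would have to be removed on Et3N-deactivated silica. The fallback closes the two rings one at a time, so that each closure gets its own catalyst. It sets out from 2 and comes back at 12 and then 13. Aldehyde 2 is masked in the flask with LiN(CH2CH2)2O (lithium morpholide) in THF at −78 °C as lithium α-morpholino alkoxide F1. n-BuLi then gives aryllithium F2, which adds to phenoxide 9 to give trilithium adduct F3. Aqueous work-up releases morpholine and the hydroxy aldehyde closes to lactol F4. The chiral acid of step 6 ionises F4 at the diaryl allyl carbon and closes only the upper pyran ring, giving chromene aldehyde F5. With the tertiary oxygen now inside the chromene, no alkoxide is left to add to the enone made next. Claisen–Schmidt condensation of F5 with 3 gives chalcone F6. NaBH4 reduction gives 12 as an isolated compound, and a second cyclisation, with whichever catalyst antipode and 3,3'-aryl group suits this ring alone, gives 13.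

Step 5 (aryllithium union). The trilithio species 8 may be poorly soluble, the unprotected alcohol 5 may cyclise before it is used, and some 1,4-addition to the chalcone is possible. The fallback uses a protected, neutral lithium reagent. It sets out from 5 and comes back at 11. Alcohol 5 is silylated (TBSCl, imidazole, DMF, 0 °C) to bis-silyl ether F7, which no longer cyclises and can be purified and dried. t-BuLi (2 equiv, THF, −78 °C) gives the soluble monolithium aryllithium F8, which adds to 9 to give dilithium adduct F9. Aqueous work-up gives adduct F10, and Bu4NF in THF at 0 °C (basic, so the acid-labile carbinols survive) removes both silyl groups to give 11.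

Step 7 (double hydroboration). Borane could place some boron at C4 of the lower unit, the hindered trisubstituted alkene of the upper unit could react slowly, and a borane β to the ring oxygen could eliminate. The fallback replaces borane addition by copper-catalysed borylation. It sets out from 13 and comes back at 15. CuCl, Xantphos and NaOt-Bu (catalytic) with B2pin2 and MeOH in THF at rt add a boryl copper species syn across each alkene from the face opposite the C2 aryl group. Copper sits at the benzylic C4 and is replaced by hydrogen with retention, giving bis(pinacolboronate) F11 with boron only at C3. NaBO3·4H2O in THF/H2O then oxidises both C–B bonds with retention to give 15.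

**Further compounds**

F1 | step 6 | lithium (morpholin-4-yl)[4,5-bis(benzyloxy)-2-bromophenyl]methanolate | [Li]OC(N1CCOCC1)c1cc(OCc2ccccc2)c(OCc2ccccc2)cc1Br
F2 | step 6 | aryllithium from F1 (lithium in place of bromine) | [Li]OC(N1CCOCC1)c1cc(OCc2ccccc2)c(OCc2ccccc2)cc1[Li]
F3 | step 6 | trilithium adduct of F2 and 9 (α-morpholino alkoxide, tertiary alkoxide, phenoxide) | [Li]OC(N1CCOCC1)c1cc(OCc2ccccc2)c(OCc2ccccc2)cc1C(O[Li])(/C=C/c1ccc(OCc2ccccc2)cc1)c1ccc(OCc2ccccc2)cc1O[Li]
F4 | step 6 | 5,6-bis(benzyloxy)-3-[4-(benzyloxy)-2-hydroxyphenyl]-3-[(E)-2-[4-(benzyloxy)phenyl]ethenyl]-1,3-dihydro-2-benzofuran-1-ol (lactol, stereocentres unassigned) | OC1OC(/C=C/c2ccc(OCc3ccccc3)cc2)(c2ccc(OCc3ccccc3)cc2O)c2cc(OCc3ccccc3)c(OCc3ccccc3)cc21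
F5 | step 6 | 4,5-bis(benzyloxy)-2-[(2S)-7-(benzyloxy)-2-[4-(benzyloxy)phenyl]-2H-chromen-4-yl]benzaldehyde | O=Cc1cc(OCc2ccccc2)c(OCc2ccccc2)cc1C1=C[C@@H](c2ccc(OCc3ccccc3)cc2)Oc2cc(OCc3ccccc3)ccc21
F6 | step 6 | (E)-1-[4-(benzyloxy)-2-hydroxyphenyl]-3-{4,5-bis(benzyloxy)-2-[(2S)-7-(benzyloxy)-2-[4-(benzyloxy)phenyl]-2H-chromen-4-yl]phenyl}prop-2-en-1-one | O=C(/C=C/c1cc(OCc2ccccc2)c(OCc2ccccc2)cc1C1=C[C@@H](c2ccc(OCc3ccccc3)cc2)Oc2cc(OCc3ccccc3)ccc21)c1ccc(OCc2ccccc2)cc1O
F7 | step 5 | bis(tert-butyldimethylsilyl) ether of 5 (alkyl and aryl silyl ether) | CC(C)(C)[Si](C)(C)OC(/C=C/c1cc(OCc2ccccc2)c(OCc2ccccc2)cc1Br)c1ccc(OCc2ccccc2)cc1O[Si](C)(C)C(C)(C)C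
F8 | step 5 | aryllithium from F7 (lithium in place of bromine) | CC(C)(C)[Si](C)(C)OC(/C=C/c1cc(OCc2ccccc2)c(OCc2ccccc2)cc1[Li])c1ccc(OCc2ccccc2)cc1O[Si](C)(C)C(C)(C)C
F9 | step 5 | dilithium adduct of F8 and 9 (tertiary alkoxide, phenoxide) | CC(C)(C)[Si](C)(C)OC(/C=C/c1cc(OCc2ccccc2)c(OCc2ccccc2)cc1C(O[Li])(/C=C/c1ccc(OCc2ccccc2)cc1)c1ccc(OCc2ccccc2)cc1O[Li])c1ccc(OCc2ccccc2)cc1O[Si](C)(C)C(C)(C)C
F10 | step 5 | bis(tert-butyldimethylsilyl) ether of 11 (silyl groups on the lower carbinol and lower phenol) | CC(C)(C)[Si](C)(C)OC(/C=C/c1cc(OCc2ccccc2)c(OCc2ccccc2)cc1C(O)(/C=C/c1ccc(OCc2ccccc2)cc1)c1ccc(OCc2ccccc2)cc1O)c1ccc(OCc2ccccc2)cc1O[Si](C)(C)C(C)(C)C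
F11 | step 7 | bis(pinacolboronate) corresponding to 15 (pinacolboryl in place of each 3-hydroxy group, same spatial arrangement) | c1ccccc1COc1ccc([C@H]2Oc3cc(OCc4ccccc4)ccc3[C@@H](c3cc(OCc4ccccc4)c(OCc4ccccc4)cc3[C@H]3Oc4cc(OCc5ccccc5)ccc4C[C@@H]3B3OC(C)(C)C(C)(C)O3)[C@@H]2B2OC(C)(C)C(C)(C)O2)cc1
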